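The retrosynthesis cuts three bonds. The first is the ester C–O bond between the malate 1-carboxyl and the terminal chain oxygen, the second is the bond between chain carbons 2 and 3 (counted from the methine, cut as an alkene), and the last is the bond between the quaternary lactone carbon and the carboxyl-bearing methine.
Enabling feature: read as a furan, the γ-lactone (O1, carbonyl C2, C3, C4, quaternary C5 with its CO2H) is a hydrogenated 5-hydroxy-2-furoic acid. The exocyclic CH(CO2H) and the next two chain carbons are Cβ, Cα and the formyl carbon of a 4-oxobut-2-enoic ester, so the C5–Cβ bond joins two flat achiral partners that already hold both core carboxyls.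
Ring, forward order: the only ring of the target is bought as a saturated lactone, aromatised to a 2-silyloxyfuran, turned into a butenolide by the C5–Cβ bond formation, and saturated later. It is never closed in the route.
Chain, forward order: the two-carbon aldehyde arm of the adduct takes up an eight-carbon ylide (Wittig). One hydrogenation saturates both alkenes and frees the terminal alcohol, an activated (R)-malic anhydride acylates it, and acid removes the two tert-butyl esters last.
Stereochemistry: the quaternary carbon (S) and the methine (R) are created together under control of a chiral imidazolidinone salt. The malate carbinol (R) is bought as D-malic acid, and the stereocentre of the bought lactone is destroyed on purpose.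

Key step: step 6

Assumption: the catalyst enantiomer and the acid/solvent pair that give the S,R core are derived from the accepted shielding model and from the behaviour of closely related furoate-derived silyloxyfurans, and are to be verified crystallographically on the key-step adduct.

Step 1
Reactants: 1 (S)-5-oxotetrahydrofuran-2-carboxylic acid
Product: 2 tert-butyl (S)-5-oxotetrahydrofuran-2-carboxylate
Conditions: Cl3CC(=NH)OtBu, BF3·OEt2 (cat.), CH2Cl2–cyclohexane, rt
Reagents that add atoms: tert-butyl 2,2,2-trichloroacetimidate, CC(C)(C)OC(=N)C(Cl)(Cl)Cl
Why: Acid-catalysed tert-butyl transfer from a trichloroacetimidate to a carboxylic acid (imidate esterification) needs neither base nor nucleophile, so the lactone stays closed, and retention at the stereocentre is of no concern because step 2 erases it.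

Step 2
Reactants: 2 tert-butyl (S)-5-oxotetrahydrofuran-2-carboxylate
Product: 3 tert-butyl 2-bromo-5-oxotetrahydrofuran-2-carboxylate (racemic)
Conditions: NBS, (PhCO2)2 (cat.), PhCF3, reflux
Reagents that add atoms: N-bromosuccinimide, O=C1N(Br)C(=O)CC1
Why: Wohl–Ziegler-type radical bromination should pick the one tertiary C–H that lies between the ring oxygen and the ester carbonyl (captodatively stabilised radical), as it does in lactide and in lactic acid derived dioxolanones, and the planar radical makes 3 racemic.

Step 3
Reactants: 3 tert-butyl 2-bromo-5-oxotetrahydrofuran-2-carboxylate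
Product: 5 tert-butyl 5-(triisopropylsilyloxy)furan-2-carboxylate, via enol lactone 4 (not isolated)
Conditions: Et3N (excess), CH2Cl2, 0 °C; then iPr3SiOTf, 0 °C to rt
Reagents that add atoms: triisopropylsilyl trifluoromethanesulfonate, CC(C)[Si](C(C)C)(C(C)C)OS(=O)(=O)C(F)(F)F
Why: Base-induced E2 loss of HBr gives enol lactone 4, whose doubly activated CH2 group is soft-enolised and O-silylated (standard butenolide to 2-silyloxyfuran conversion) with aromatisation as driving force; a shift of the double bond of 4 into conjugation would be harmless, since both isomers give 5.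

Step 4
Reactants: 6 tert-butyl (triphenylphosphoranylidene)acetate; 7 2,2-dimethoxyacetaldehyde
Product: 8 tert-butyl (E)-4,4-dimethoxybut-2-enoate
Conditions: CH2Cl2, rt (7 used as its commercial aqueous solution)
Reagents that add atoms: none
Why: Wittig olefination with an ester-stabilised ylide is E-selective in an aprotic solvent and tolerates the water that comes with the aldehyde; a minor Z isomer is removed by chromatography.

Step 5
Reactants: 8 tert-butyl (E)-4,4-dimethoxybut-2-enoate
Product: 9 tert-butyl (E)-4-oxobut-2-enoate
Conditions: Amberlyst-15, acetone–H2O, rt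
Reagents that add atoms: water, O
Why: Acid-catalysed acetal hydrolysis on a sulfonic acid resin in wet acetone, the usual way to unmask γ-oxo-enoates and fumaraldehyde monoacetals, is far too mild to ionise a tert-butyl ester and leaves the E alkene as the more stable isomer.

Step 6
Reactants: 5 tert-butyl 5-(triisopropylsilyloxy)furan-2-carboxylate; 9 tert-butyl (E)-4-oxobut-2-enoate
Product: 12 tert-butyl (2S)-2-[(2R)-1-tert-butoxy-1,4-dioxobutan-2-yl]-5-oxo-2,5-dihydrofuran-2-carboxylate, via iminium triflate 10 (not isolated), via silyloxyfuranium enamine 11 (not isolated)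
Conditions: (2S,5S)-5-benzyl-2-tert-butyl-3-methylimidazolidin-4-one·CF3SO3H (20 mol %), H2O (2 equiv), CHCl3, −20 °C
Reagents that add atoms: water, O
Why: The catalyst condenses with the formyl group of 9 to the E-configured iminium ion 10, and the silyl dienol ether 5 attacks it through its ester-bearing ring carbon (C5 in lactone numbering) at the alkene carbon β to nitrogen, which dearomatises the furan to the silyloxyfuranium enamine 11; water then takes the silyl group and hydrolyses the enamine, so that 12 is released and the catalyst salt returns. The closest known reaction type is the iminium-catalysed vinylogous Mukaiyama–Michael addition of 2-silyloxyfurans, 5-alkoxycarbonyl ones included, to enals such as 4-oxobutenoates, so only the ester alkyl groups are new here. No ring is closed, because the five-membered ring of 12 is the furan ring of 5 in its butenolide form. The methine centre is controlled by the catalyst, whose benzyl and tert-butyl groups cover one face of 10 and leave the Si face of Cβ open (R), and the quaternary centre by the furan face that meets it, Si at C5 (S, like topicity), a pairing for which the triflate counter-ion in a chlorinated solvent is chosen because acid cocatalyst and solvent are the known switch between the two diastereomeric series with furoate donors. The step needs 1,4- instead of 1,2-addition, attack β to the iminium and not β to the ester, C5 instead of C3 reactivity of the furan, and both facial selectivities: the far stronger acceptor character of the iminium end of 9 and the shielded iminium carbon secure the first two, and the silyloxy group of 5, which pushes electron density to the distal C5 and lets the conjugated butenolide form, secures the third. The configuration of 12 should be confirmed by X-ray analysis of a crystalline derivative before material is carried on, with the mirror-image catalyst at hand should the absolute sense be reversed.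

Step 7
Reactants: 13 octane-1,8-diol
Product: 14 8-bromooctan-1-ol
Conditions: 48% aq. HBr, toluene, reflux
Reagents that add atoms: hydrogen bromide, Br
Why: Substitution of one protonated hydroxyl by bromide under two-phase conditions is the standard monobromination of α,ω-diols, the bromo alcohol being drawn into the toluene phase where it reacts on much more slowly than the diol.

Step 8
Reactants: 14 8-bromooctan-1-ol
Product: 15 benzyl 8-bromooctyl ether
Conditions: BnOC(=NH)CCl3, CF3SO3H (cat.), CH2Cl2–cyclohexane, 0 °C to rt
Reagents that add atoms: benzyl 2,2,2-trichloroacetimidate, N=C(OCc1ccccc1)C(Cl)(Cl)Cl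
Why: Acid-catalysed benzylation with a benzyl trichloroacetimidate protects the alcohol without any base, so that neither ether formation by self-alkylation nor elimination of the primary bromide can occur.

Step 9
Reactants: 15 benzyl 8-bromooctyl ether
Product: 16 (8-benzyloxyoctyl)triphenylphosphonium bromide
Conditions: PPh3, MeCN, reflux
Reagents that add atoms: triphenylphosphine, c1ccc(cc1)P(c1ccccc1)c1ccccc1
Why: Quaternisation of triphenylphosphine by backside displacement at an unhindered primary bromide is reliable, and the salt can be freed from neutral material by precipitation and dried azeotropically.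

Step 10
Reactants: 12 tert-butyl (2S)-2-[(2R)-1-tert-butoxy-1,4-dioxobutan-2-yl]-5-oxo-2,5-dihydrofuran-2-carboxylate; 16 (8-benzyloxyoctyl)triphenylphosphonium bromide
Product: 18 tert-butyl (2S)-2-[(2R,4Z)-12-(benzyloxy)-1-tert-butoxy-1-oxododec-4-en-2-yl]-5-oxo-2,5-dihydrofuran-2-carboxylate, via phosphonium ylide 17 (not isolated)
Conditions: 16 (1.2 equiv), NaN(SiMe3)2 (1.1 equiv), THF, 0 °C; ylide solution added slowly to 12, THF, −78 °C
Reagents that add atoms: none
Why: Wittig olefination with a lithium-free, non-stabilised ylide is very fast at low temperature and Z-selective (the geometry is later irrelevant), and slow addition of a ylide solution that holds no excess amide base to the aldehyde keeps the medium from becoming basic, so that retro-Michael cleavage, epimerisation of the methine and conjugate addition to the butenolide should not compete, as is known for closely related butenolide aldehydes.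

Step 11
Reactants: 18 tert-butyl (2S)-2-[(2R,4Z)-12-(benzyloxy)-1-tert-butoxy-1-oxododec-4-en-2-yl]-5-oxo-2,5-dihydrofuran-2-carboxylate
Product: 19 tert-butyl (2S)-2-[(2R)-1-tert-butoxy-12-hydroxy-1-oxododecan-2-yl]-5-oxooxolane-2-carboxylate
Conditions: H2 (1 atm), Pd/C, EtOH, rt
Reagents that add atoms: none
Why: Heterogeneous catalytic hydrogenation saturates the chain alkene and the butenolide alkene and hydrogenolyses the benzyl ether in one operation; no stereocentre is formed or touched, and the tert-butyl esters and the lactone are inert.

Step 12
Reactants: 20 (R)-malic acid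
Product: 21 (3R)-2,5-dioxooxolan-3-yl trifluoroacetate
Conditions: (CF3CO)2O, neat, 0 °C to rt; volatiles removed in vacuo, used crude
Reagents that add atoms: trifluoroacetic anhydride, O=C(OC(=O)C(F)(F)F)C(F)(F)F
Why: Trifluoroacetic anhydride dehydrates the 1,4-diacid to the five-membered cyclic anhydride and acylates the hydroxyl, a known activation of malic acid in which no bond to the stereocentre is broken, so that R is kept.

Step 13
Reactants: 19 tert-butyl (2S)-2-[(2R)-1-tert-butoxy-12-hydroxy-1-oxododecan-2-yl]-5-oxooxolane-2-carboxylate; 21 (3R)-2,5-dioxooxolan-3-yl trifluoroacetate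
Product: 23 (3R)-4-{[(11R)-12-tert-butoxy-11-[(2S)-2-(tert-butoxycarbonyl)-5-oxooxolan-2-yl]-12-oxododecyl]oxy}-3-hydroxy-4-oxobutanoic acid, via O-trifluoroacetyl half-ester 22 (not isolated)
Conditions: 21 (3 equiv), CH2Cl2, 0 °C to rt, no base; then THF–H2O, rt
Reagents that add atoms: none
Why: Regioselective alcoholysis of an unsymmetrical cyclic anhydride: the carbonyl next to the strongly electron-withdrawing trifluoroacetoxy carbon is the more electrophilic one, so the primary alcohol should open 21 there to 22, and the labile trifluoroacetate is hydrolysed in the aqueous second stage, which also turns the excess of 21 into water-soluble malic acid.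

Step 14
Reactants: 23 (3R)-4-{[(11R)-12-tert-butoxy-11-[(2S)-2-(tert-butoxycarbonyl)-5-oxooxolan-2-yl]-12-oxododecyl]oxy}-3-hydroxy-4-oxobutanoic acid
Product: 24 (2S)-2-[(1R)-1-carboxy-11-{[(2R)-3-carboxy-2-hydroxypropanoyl]oxy}undecyl]-5-oxooxolane-2-carboxylic acid (CNP0457473.2)
Conditions: CF3CO2H–CH2Cl2, 0 °C to rt; evaporation, then lyophilisation from aqueous MeCN
Reagents that add atoms: none
Why: Acidolysis of tert-butyl esters by alkyl–oxygen cleavage works in anhydrous acid, to which the primary malate ester, the γ-lactone and the three stereocentres are inert, and a trifluoroacetate that may form on the carbinol falls off during the aqueous lyophilisation.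

Compound list
1 | (S)-5-oxotetrahydrofuran-2-carboxylic acid | OC(=O)[C@@H]1CCC(=O)O1 | starting material
2 | tert-butyl (S)-5-oxotetrahydrofuran-2-carboxylate | CC(C)(C)OC(=O)[C@@H]1CCC(=O)O1 | intermediate
3 | tert-butyl 2-bromo-5-oxotetrahydrofuran-2-carboxylate (racemic) | CC(C)(C)OC(=O)C1(Br)CCC(=O)O1 | intermediate
4 | tert-butyl 5-oxo-4,5-dihydrofuran-2-carboxylate (enol lactone, formed in situ) | CC(C)(C)OC(=O)C1=CCC(=O)O1 | intermediate
5 | tert-butyl 5-(triisopropylsilyloxy)furan-2-carboxylate | CC(C)[Si](C(C)C)(C(C)C)Oc1ccc(C(=O)OC(C)(C)C)o1 | intermediate
6 | tert-butyl (triphenylphosphoranylidene)acetate | CC(C)(C)OC(=O)C=P(c1ccccc1)(c1ccccc1)c1ccccc1 | starting material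
7 | 2,2-dimethoxyacetaldehyde | COC(OC)C=O | starting material
8 | tert-butyl (E)-4,4-dimethoxybut-2-enoate | COC(OC)/C=C/C(=O)OC(C)(C)C | intermediate
9 | tert-butyl (E)-4-oxobut-2-enoate | O=C/C=C/C(=O)OC(C)(C)C | intermediate
10 | E-iminium triflate from 9 and the (2S,5S)-imidazolidinone catalyst (formed in situ) | O=C1N(C)[C@@H](C(C)(C)C)/[N+](=C/C=C/C(=O)OC(C)(C)C)[C@H]1Cc2ccccc2.[O-]S(=O)(=O)C(F)(F)F | intermediate
11 | silyloxyfuranium enamine triflate, the C–C adduct before loss of silicon and hydrolysis (formed in situ) | O=C1N(C)[C@@H](C(C)(C)C)N(/C=C/[C@@H](C(=O)OC(C)(C)C)[C@]2(C(=O)OC(C)(C)C)C=CC(O[Si](C(C)C)(C(C)C)C(C)C)=[O+]2)[C@H]1Cc2ccccc2.[O-]S(=O)(=O)C(F)(F)F | intermediate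
12 | tert-butyl (2S)-2-[(2R)-1-tert-butoxy-1,4-dioxobutan-2-yl]-5-oxo-2,5-dihydrofuran-2-carboxylate | O=CC[C@@H](C(=O)OC(C)(C)C)[C@]1(C(=O)OC(C)(C)C)C=CC(=O)O1 | intermediate
13 | octane-1,8-diol | OCCCCCCCCO | starting material
14 | 8-bromooctan-1-ol | OCCCCCCCCBr | intermediate
15 | benzyl 8-bromooctyl ether | BrCCCCCCCCOCc1ccccc1 | intermediate
16 | (8-benzyloxyoctyl)triphenylphosphonium bromide | [Br-].C(CCCCCCCOCc1ccccc1)[P+](c1ccccc1)(c1ccccc1)c1ccccc1 | intermediate
17 | (8-benzyloxyoctylidene)triphenylphosphorane (formed in situ) | C(CCCCCCCOCc1ccccc1)=P(c1ccccc1)(c1ccccc1)c1ccccc1 | intermediate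
18 | tert-butyl (2S)-2-[(2R,4Z)-12-(benzyloxy)-1-tert-butoxy-1-oxododec-4-en-2-yl]-5-oxo-2,5-dihydrofuran-2-carboxylate | c1ccccc1COCCCCCCC/C=C\C[C@@H](C(=O)OC(C)(C)C)[C@]1(C(=O)OC(C)(C)C)C=CC(=O)O1 | intermediate
19 | tert-butyl (2S)-2-[(2R)-1-tert-butoxy-12-hydroxy-1-oxododecan-2-yl]-5-oxooxolane-2-carboxylate | OCCCCCCCCCC[C@@H](C(=O)OC(C)(C)C)[C@]1(C(=O)OC(C)(C)C)CCC(=O)O1 | intermediate
20 | (R)-malic acid (D-malic acid) | O=C(O)C[C@@H](O)C(=O)O | starting material
21 | (3R)-2,5-dioxooxolan-3-yl trifluoroacetate, i.e. (R)-O-trifluoroacetylmalic anhydride | O=C1C[C@@H](OC(=O)C(F)(F)F)C(=O)O1 | intermediate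
22 | O-trifluoroacetyl derivative of 23 (formed in situ) | O=C(O)C[C@@H](OC(=O)C(F)(F)F)C(=O)OCCCCCCCCCC[C@@H](C(=O)OC(C)(C)C)[C@]1(C(=O)OC(C)(C)C)CCC(=O)O1 | intermediate
23 | (3R)-4-{[(11R)-12-tert-butoxy-11-[(2S)-2-(tert-butoxycarbonyl)-5-oxooxolan-2-yl]-12-oxododecyl]oxy}-3-hydroxy-4-oxobutanoic acid | O=C(O)C[C@@H](O)C(=O)OCCCCCCCCCC[C@@H](C(=O)OC(C)(C)C)[C@]1(C(=O)OC(C)(C)C)CCC(=O)O1 | intermediate
24 | (2S)-2-[(1R)-1-carboxy-11-{[(2R)-3-carboxy-2-hydroxypropanoyl]oxy}undecyl]-5-oxooxolane-2-carboxylic acid (CNP0457473.2) | O=C(O)C[C@@H](O)C(=O)OCCCCCCCCCC[C@@H](C(=O)O)[C@]1(C(=O)O)CCC(=O)O1 | target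

Total step count: 14.
Longest linear sequence: 8 steps (steps 1, 2, 3, 6, 10, 11, 13, 14).

Steps most likely to fail

Step 6. Facial selection at the ester-bearing furan carbon may erode or turn over, because this carbon now carries a tert-butyl ester instead of a small alkyl ester. Protodesilylation of 5 by the wet acid salt may also outrun a slow bond formation at the crowded site. The fallback is a silicon-free, direct vinylogous Michael addition. It sets out from bromide 3, which is treated with Et3N alone so that enol lactone 4 can be isolated. Compound 4 then serves as the pronucleophile towards 9 under (S)-α,α-diphenylprolinol trimethylsilyl ether (20 mol %) and benzoic acid in toluene at 0 °C, a known reaction type for γ-substituted deconjugated butenolides and enals. The nucleophile is now a dienol or dienolate paired with the catalyst system rather than a free silyl dienol ether. A differently organised transition state therefore decides the furan face, while the bulky diarylmethyl group leaves the same enal face open. The sequence comes back to the route at 12 and makes no compound outside the list (entry F0).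

Step 13. With the alcohol as the limiting partner and no base, the ring opening may be slow, attack may leak to the distal carbonyl, and the trifluoroacetyl group may be transferred to the chain alcohol. The fallback reverses the polarity and alkylates a carboxylate instead of acylating the alcohol. It sets out from 19, which is converted with iodine, PPh3 and imidazole in CH2Cl2 into tert-butyl (2S)-2-[(2R)-1-tert-butoxy-12-iodo-1-oxododecan-2-yl]-5-oxooxolane-2-carboxylate F1. Commercial D-aspartic acid 4-tert-butyl ester is diazotised (NaNO2, aqueous AcOH, 0 °C, retention by double inversion) to (2R)-4-tert-butoxy-2-hydroxy-4-oxobutanoic acid F2. Only the 1-carboxyl of this acid is free, so the regiochemistry no longer depends on selectivity. O-Alkylation of F2 by F1 (Cs2CO3, DMF, rt) needs no protection of the carbinol and should give the tri-tert-butyl ester of the target F3. The acidolysis of step 14 then removes three tert-butyl groups instead of two and comes back to the route at 24.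

Step 2. Premature thermal loss of HBr may be followed by further bromination of the newly activated methylene group. Hydrogen abstraction may also occur at the other ring positions, or the tert-butyl ester may be lost to adventitious acid. The fallback is an ionic dehydrogenation by selenoxide elimination. It sets out from 2, which is enolised with LiN(SiMe3)2 in THF at −78 °C and quenched with PhSeBr to give tert-butyl (2S)-5-oxo-4-(phenylselanyl)oxolane-2-carboxylate F4. Oxidation with H2O2 in CH2Cl2 at 0 °C and spontaneous syn elimination should give tert-butyl (2S)-5-oxo-2,5-dihydrofuran-2-carboxylate F5. Silylation of F5 with iPr3SiOTf and Et3N, as in the second half of step 3, comes back to the route at 5. If enolisation takes place at the ester-bearing carbon instead, the same two operations lead to 4, which is silylated to the same furan, so the site of deprotonation does not matter.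

Further compounds
F0 | step 6 | none | none
F1 | step 13 | tert-butyl (2S)-2-[(2R)-1-tert-butoxy-12-iodo-1-oxododecan-2-yl]-5-oxooxolane-2-carboxylate | ICCCCCCCCCC[C@@H](C(=O)OC(C)(C)C)[C@]1(C(=O)OC(C)(C)C)CCC(=O)O1
F2 | step 13 | (2R)-4-tert-butoxy-2-hydroxy-4-oxobutanoic acid | CC(C)(C)OC(=O)C[C@@H](O)C(=O)O
F3 | step 13 | tri-tert-butyl ester of the target | CC(C)(C)OC(=O)C[C@@H](O)C(=O)OCCCCCCCCCC[C@@H](C(=O)OC(C)(C)C)[C@]1(C(=O)OC(C)(C)C)CCC(=O)O1
F4 | step 2 | tert-butyl (2S)-5-oxo-4-(phenylselanyl)oxolane-2-carboxylate | CC(C)(C)OC(=O)[C@@H]1CC([Se]c2ccccc2)C(=O)O1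
F5 | step 2 | tert-butyl (2S)-5-oxo-2,5-dihydrofuran-2-carboxylate | CC(C)(C)OC(=O)[C@@H]1C=CC(=O)O1
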